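Readings and results are calculated for substances that don't exist; scatter was added.

In a one-step world, substrate + reagent → mono adduct, Sunday's flask would have lost substrate mole for mole with its 0.38 M of reagent, but at 10.0 min it had lost 0.308 M. Wednesday's flask, with the same reagent, ran its substrate down to 1.5 %, which speaks against an equilibrium. So I took reagent to have a second, first-order way out.

| flask | substrate | reagent | remark | time |
|---|---|---|---|---|
| Wednesday's | 0.15 M | 0.38 M | run made earlier |  |
| Sunday's | 0.41 M | 0.38 M | run made earlier |  |
| Thursday's | 1.2 M | 0.38 M | run made earlier |  |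
| Friday's | 0.40 M | 0.21 M | run made earlier |  |
| elm | 0.12 M | 0.600 M |  | 20 min |
| birch | 0.40 M | 0.100 M |  | 20 min |
| larch | 1.5 M | 0.120 M |  | 20 min |
| oak | 0.60 M | 0.100 M |  | 20 min |
| alder | 0.40 M | 0.380 M |  | 20 min |

| run | time / min | mono adduct / % | substrate / % |
|---|---|---|---|
| Wednesday's | 0.833 | 49.0 | 46.2 |
| Wednesday's | 2.00 | 77.7 | 21.9 |
| Wednesday's | 4.00 | 89.4 | 9.9 |
| Wednesday's | 10.0 | 91.3 | 1.5 |
| Sunday's | 0.833 | 43.4 | 55.1 |
| Sunday's | 2.00 | 61.6 | 37.9 |
| Sunday's | 4.00 | 70.5 | 29.8 |
| Sunday's | 10.0 | 73.1 | 24.8 |
| Thursday's | 0.833 | 26.7 | 72.6 |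
| Thursday's | 2.00 | 30.2 | 70.8 |
| Thursday's | 4.00 | 29.1 | 70.0 |
| Thursday's | 10.0 | 29.8 | 70.4 |
| Friday's | 0.833 | 25.6 | 73.2 |
| Friday's | 2.00 | 37.3 | 61.4 |
| Friday's | 4.00 | 42.1 | 55.9 |
| Friday's | 10.0 | 41.6 | 54.4 |

(readings scatter by 1 percentage point)

- the numbers in the tables scatter with a standard deviation of 1 percentage point

- ranking by amount of mono adduct, in percent of the substrate charged, from high to low, at 20 min (elm / birch / larch / oak / alder)
- the amount of mono adduct, in percent of the substrate charged of the flask you put first, at 20 min
- the amount of mono adduct, in percent of the substrate charged of the flask you put last, at 20 min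

A reagent molecule then has two lifetimes: one towards substrate, which shortens as [substrate] rises, and one towards its own loss, which does not. Their ratio needs no clock. I call the [substrate] at which the two lifetimes are equal the break-even concentration a; at that [substrate] reagent divides evenly between the two paths. Dividing one rate by the other removes time, and once reagent is used up,

reagent charged = substrate lost + a·ln(substrate charged/substrate left).

Taking Sunday's reagent as used up by 10.0 min, I read a = 0.0514 M; Friday's run reads 0.0453 M.

In larch, reagent is the limiting reagent, since 0.120 M is set against 1.5 M of substrate. Its mean [substrate] is about 1.44 M, far above a, so substrate takes a share [substrate]/([substrate] + a) = 96.6 % of the reagent. My reckoning for larch is therefore 7.73 % mono adduct. Among the reagent-poor flasks, the ceiling is reagent over substrate: birch 25.0 %, oak 16.7 %, larch 8.00 %.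

By this relation, taking substrate down to one part in 100 costs elm 0.357 M of reagent, less than its 0.600 M. The same end would cost alder 0.637 M, more than its 0.380 M. So I put elm above alder. Wednesday's balance, short by 7.2 points at 10.0 min, warned me that elm's mono adduct might not hold the full charge.

The forecast used the same relation with a = 0.055 M, on the ground that “Reagent must also decay on its own”. It gave elm > alder > birch > oak > larch, with 83 % (76 % to 88 %) for the first flask and 7.7 % (7.2 % to 8.2 %) for the last.

The flasks came out as elm > alder > birch > oak > larch, with elm at 85.1 % and larch at 7.76 %, so the forecast's order held and both values lay inside its ranges.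

    substrate + reagent → mono adduct (k = 0.0470 M⁻¹ s⁻¹)
    reagent + mono adduct → bis adduct (k = 9.50 × 10⁻⁴ M⁻¹ s⁻¹)
    reagent + bis adduct → triple product (k = 0.0560 M⁻¹ s⁻¹)
    reagent ⇌ dormant form (K = 16.0, k = 0.00240 s⁻¹)

In larch at 20.0 min, the dormant form stood at 0.00346 M, beside the 0.00414 M of reagent that my share had sent away from substrate. On oak, the same a, with a mean [substrate] of 0.550 M, gives a share of 91.5 % and so 15.2 % mono adduct. Oak held 15.4 % at 20.0 min.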